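(The data were computed for substances that don't exist, and the scatter is random.)

If a flask's substrate loses a fixed fraction of itself per day, the charge drops out of the substrate's own percentage, so I reckoned with the fraction left rather than the fraction made.

| setting | blue | teal | flask |
|---|---|---|---|
| substrate | 0.050 M | 0.075 M | 0.050 M |
| remark | the very flask that is asked about, followed so far | run made earlier |  |
| time |  |  | 15 d |

- blue (time / d: target / %, substrate / %): 0.333: 5, 57; 0.833: 14, 22; 2.50: 15, 0; 8.00: 0, 0
- teal (time / d: target / %, substrate / %): 0.333: 4, 55; 1.25: 19, 10; 4.00: 7, 2; 15.0: 0, 0

(readings scatter by 1.5 percentage points)



* time, not beyond 15 d, at which the flask holds most target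
* the amount of target, in percent of the substrate charged, at that time
* earliest time at which at least nineteen twentieths of that best amount are there, in d
* latest time at which they still are, in d

From the first blue reading I took the substrate clock, the apparent first-order rate constant of the fraction left:

clock = −ln(fraction left) / time = 1.69 d⁻¹

The first teal reading, at a charge of 0.075 M, gave about the same, 1.80 d⁻¹.

The fastest rung of my ladder was therefore the substrate, halving in 0.411 d. Next came the lag of the target: at 0.333 d the blue run had lost 43.0 % of its substrate but showed 5 % target. The slowest rung was the fall of the target, which in the teal run went from 19 % to 7 % and so halved in 1.91 d, slower than the substrate, while the 15 d allowed lay far beyond it.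

The highest target reading stood in the teal run with 10 % substrate left, so I looked for the peak of this flask at that same fraction:

time of peak = −ln(fraction left) / clock = 1.36 d

The forecast, holding that “its rate shows no clear dependence on concentration”, put the best at 1.4 d with 19 %, and the window from 1.1 d to 1.85 d; my time lay close to its time.

The flask gave 17.2 % at 1.27 d, with the window from 0.966 d to 1.67 d, and all four forecast values held within their margins.

    substrate → intermediate A (k = 0.0592 h⁻¹)
    substrate ⇌ intermediate B (K = 5.60, k = 0.0149 h⁻¹)
    intermediate A ⇌ target (K = 0.958, k = 0.0666 h⁻¹)
    target → over-reaction product (k = 0.0536 h⁻¹)
    substrate + intermediate A → side product (k = 0.241 M⁻¹ h⁻¹)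

At that best time the clock left 11.7 % of the substrate, and the flask held 9.77 %. For the neighbour, charged with 0.020 M, I kept the same clock, which gave it the same 11.7 % of its substrate at that time. Its simulated best is 18.0 % against 17.2 % here, and the substrate left at 15.0 d is 0.35 % against 0.34 %. The side product does move with the charge, standing at 3.29 % in the neighbour against 7.75 % in this flask at 15.0 d.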